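The hydroazulene is opened at the ring-fusion bond C1–C5 and at the ring alkene C8=C9 (numbering below). Reading C4 as a carboxyl carbon and C2=C3 as a vinyl group turns C4–C5–C6(OH) into a β-hydroxy ester, whose (E)-3-methylhexa-2,5-dienyl alcohol part carries C1–C3, C9 and C10. The key step exploits the C6 carbinol next to the vicinal pair C1/C5 of the seven-membered ring: in one flask the chelated ester dianion undergoes an Ireland–Claisen rearrangement that relays the C6 configuration to C5 and the quaternary C1, and ring-closing metathesis then joins the allyl group on C1 to the 2-methylallyl group on C6. An aldol closure C3–C4 adds the five-membered ring.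

Key step: step 5

Remark on numbering: C1 is the methyl-bearing ring-fusion carbon, C2 the angeloyloxy carbon, C3 the ring CH2, C4 the isopropyl carbinol carbon, C5 the ring-fusion CH, C6 the anisoyloxy carbon, C7 a CH2, C8 the methyl-bearing alkene carbon, C9 the alkene CH and C10 a CH2.
Remark on the chemistry: 1, 4 and all reagents on the Conditions lines are taken as commercial; lithium salts formed in steps 5, 6 and 8 are written as the neutral compounds; 11 is written open-chain although it may close reversibly to a hemiketal with the C6 hydroxyl.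

Step 1
Reactants: 1 ethyl (3R)-4-chloro-3-hydroxybutanoate
Product: 2 ethyl [(2R)-oxiran-2-yl]acetate
Conditions: Ag2O (1.5 equiv), DME, 60 °C, dark
Reagents that add atoms: none
Why: Silver-assisted intramolecular Williamson etherification (chlorohydrin to epoxide) runs without strong base, so the β-hydroxy ester should not eliminate and the carbinol centre is untouched.

Step 2
Reactants: 2 ethyl [(2R)-oxiran-2-yl]acetate
Product: 3 ethyl (3S)-3-hydroxy-5-methylhex-5-enoate
Conditions: CH2=C(CH3)MgBr (1.5 equiv), CuI (0.1 equiv), THF, −40 °C; aq NH4Cl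
Reagents that add atoms: isopropenylmagnesium bromide, C=C(C)[Mg]Br
Why: Copper-catalysed Grignard opening of a terminal epoxide (SN2 at the CH2 terminus) should outrun attack on the ester at −40 °C, so the future C6 centre is carried through unchanged (its descriptor changes from R to S by priority only).

Step 3
Reactants: 4 pent-1-en-4-yne
Product: 6 (2E)-3-methylhexa-2,5-dien-1-ol, via alkenylalane 5 (not isolated)
Conditions: Me3Al (2 equiv), Cp2ZrCl2 (0.25 equiv), CH2Cl2, 0 °C to rt; then n-BuLi (1 equiv), THF, −78 °C, (CH2O)n, rt; aq HCl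
Reagents that add atoms: trimethylaluminium, C[Al](C)C; formaldehyde (as paraformaldehyde), C=O
Why: Zirconium-catalysed methylalumination of the terminal alkyne (Negishi carboalumination) is a syn addition with aluminium on the terminal carbon, and hydroxymethylation of the derived alanate with retention fixes the E trisubstituted alkene that later defines C1.

Step 4
Reactants: 3 ethyl (3S)-3-hydroxy-5-methylhex-5-enoate, 6 (2E)-3-methylhexa-2,5-dien-1-ol
Product: 7 (2E)-3-methylhexa-2,5-dien-1-yl (3S)-3-hydroxy-5-methylhex-5-enoate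
Conditions: Ti(OEt)4 (0.2 equiv), 6 (1.5 equiv), toluene, 100 °C, 4 Å molecular sieves (removal of EtOH)
Reagents that add atoms: none
Why: Titanate-catalysed transesterification driven by removal of ethanol is neutral, so the β-hydroxy ester should neither dehydrate nor epimerise.

Step 5
Reactants: 7 (2E)-3-methylhexa-2,5-dien-1-yl (3S)-3-hydroxy-5-methylhex-5-enoate
Product: 9 (1S,2S,7S)-2-ethenyl-7-hydroxy-2,5-dimethylcyclohept-4-ene-1-carboxylic acid, via Claisen acid 8 (not isolated)
Conditions: LDA (LiN(iPr)2, 2.3 equiv), THF, −78 °C, then warm to 50 °C; cool to 0 °C, AcOH (5 equiv); dilute with degassed toluene to 0.005 M, second-generation Grubbs catalyst (H2IMes)(PCy3)Cl2Ru=CHPh (5 mol %), 80 °C; aq HCl work-up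
Reagents that add atoms: none
Why: Two equivalents of base give the lithium-chelated β-oxido ester enolate (C6 cis to the enolate O–Li), which on warming undergoes a [3,3]-sigmatropic shift through the chair array C5=C4(O)–O–C3–C2=C1, making C1–C5 and releasing C2=C3 as a vinyl group and C4 as the carboxylate; after neutralisation the ruthenium carbene loads onto the unhindered allyl CH=CH2 on C1 and closes onto the 2-methylallyl group on C6, making C8=C9 with loss of ethylene. The closest known reactions are the Ireland–Claisen-type rearrangement of allyl β-hydroxy ester dianions and the ring-closing metathesis of 1,8-dienes to 1-methylcycloheptenes, here run in one flask. The only ring closed is the seven-membered one, by ring-closing olefin metathesis that gives the endocyclic trisubstituted alkene; the sigmatropic step closes no ring. C5 is set by attack of the allyl terminus on the enolate face anti to the C7 chain of the six-membered chelate (the sense of the Fráter–Seebach alkylation, giving the 5,6-anti acid), and the quaternary C1 is set relative to C5 by the chair with the E alkene, which puts the C10 methylene equatorial and the methyl axial. The step needs chair over boat, one enolate geometry, facial bias and seven- over six-ring metathesis; the chelate and the E alkene should secure the first three, and the neopentyl vinyl group on C1 should be too hindered to compete with the allyl group for the catalyst.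

Step 6
Reactants: 9 (1S,2S,7S)-2-ethenyl-7-hydroxy-2,5-dimethylcyclohept-4-ene-1-carboxylic acid
Product: 10 1-[(1S,2S,7S)-2-ethenyl-7-hydroxy-2,5-dimethylcyclohept-4-en-1-yl]-2-methylpropan-1-one
Conditions: iPrLi (4 equiv), THF, −78 to 0 °C; then dilute aq HCl
Reagents that add atoms: isopropyllithium, [Li]C(C)C
Why: Addition of an alkyllithium to a lithium carboxylate stops at the gem-dialkoxide, which gives the ketone only on aqueous work-up (carboxylic acid to ketone conversion), the first two equivalents merely deprotonating the acid and the C6 hydroxyl.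

Step 7
Reactants: 10 1-[(1S,2S,7S)-2-ethenyl-7-hydroxy-2,5-dimethylcyclohept-4-en-1-yl]-2-methylpropan-1-one
Product: 11 1-[(1S,2R,7S)-2-acetyl-7-hydroxy-2,5-dimethylcyclohept-4-en-1-yl]-2-methylpropan-1-one
Conditions: PdCl2 (0.1 equiv), CuCl (1 equiv), O2 (1 atm), DMF–H2O (7:1), rt
Reagents that add atoms: water, O
Why: In the Tsuji–Wacker oxidation divalent palladium activates only the monosubstituted vinyl group for Markovnikov attack by water, giving the methyl ketone, while the trisubstituted ring alkene should stay inert.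

Step 8
Reactants: 11 1-[(1S,2R,7S)-2-acetyl-7-hydroxy-2,5-dimethylcyclohept-4-en-1-yl]-2-methylpropan-1-one
Product: 12 (3R,3aS,4S,8aR)-3,4-dihydroxy-6,8a-dimethyl-3-(propan-2-yl)-3,3a,4,5,8,8a-hexahydroazulen-1(2H)-one
Conditions: LiN(SiMe3)2 (2.2 equiv), THF, −78 to −20 °C; AcOH quench
Reagents that add atoms: none
Why: Intramolecular aldol addition of the kinetic lithium enolate of the methyl ketone (C3) to the isopropyl ketone (C4) closes the cyclopentane, and lithium bridging between the C6 alkoxide and the C4 carbonyl oxygen should hold that oxygen on the side of C6, so that the new C4 hydroxyl is cis to the angular methyl and the isopropyl group is cis to H5.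

Step 9
Reactants: 12 (3R,3aS,4S,8aR)-3,4-dihydroxy-6,8a-dimethyl-3-(propan-2-yl)-3,3a,4,5,8,8a-hexahydroazulen-1(2H)-one
Product: 13 (3R,3aS,4S,8aR)-3-hydroxy-6,8a-dimethyl-1-oxo-3-(propan-2-yl)-1,2,3,3a,4,5,8,8a-octahydroazulen-4-yl 4-methoxybenzoate
Conditions: 4-methoxybenzoyl chloride (1.5 equiv), pyridine, DMAP (0.1 equiv), CH2Cl2, 0 °C to rt
Reagents that add atoms: 4-methoxybenzoyl chloride, COc1ccc(cc1)C(Cl)=O
Why: DMAP-catalysed acylation with an acyl chloride should discriminate the secondary C6 hydroxyl from the tertiary C4 hydroxyl on steric grounds.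

Step 10
Reactants: 13 (3R,3aS,4S,8aR)-3-hydroxy-6,8a-dimethyl-1-oxo-3-(propan-2-yl)-1,2,3,3a,4,5,8,8a-octahydroazulen-4-yl 4-methoxybenzoate
Product: 14 (1R,3R,3aS,4S,8aR)-1,3-dihydroxy-6,8a-dimethyl-3-(propan-2-yl)-1,2,3,3a,4,5,8,8a-octahydroazulen-4-yl 4-methoxybenzoate
Conditions: NaBH4 (2 equiv), MeOH, −20 °C
Reagents that add atoms: none
Why: Borohydride reduction of the cyclopentanone should deliver hydride to C2 from the face opposite the angular methyl on the adjacent C1 (as in 17-oxo steroids), giving the C2 hydroxyl cis to that methyl, while the aryl ester is not reduced.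

Step 11
Reactants: 14 (1R,3R,3aS,4S,8aR)-1,3-dihydroxy-6,8a-dimethyl-3-(propan-2-yl)-1,2,3,3a,4,5,8,8a-octahydroazulen-4-yl 4-methoxybenzoate
Product: 15 (1R,3R,3aS,4S,8aR)-3-hydroxy-4-[(4-methoxybenzoyl)oxy]-6,8a-dimethyl-3-(propan-2-yl)-1,2,3,3a,4,5,8,8a-octahydroazulen-1-yl (2Z)-2-methylbut-2-enoate
Conditions: (2Z)-2-methylbut-2-enoic acid (3 equiv), 2,4,6-trichlorobenzoyl chloride (3 equiv), Et3N (6 equiv), toluene, rt; then 14, 80 °C
Reagents that add atoms: (2Z)-2-methylbut-2-enoic acid (angelic acid), C/C=C(/C)C(=O)O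
Why: Yamaguchi esterification through the mixed 2,4,6-trichlorobenzoic anhydride, run without DMAP, should acylate the secondary C2 hydroxyl with retention of the Z (angelate) geometry and leave the tertiary hydroxyl alone.

Compound list
1 | ethyl (3R)-4-chloro-3-hydroxybutanoate | CCOC(=O)C[C@@H](O)CCl | starting material
2 | ethyl [(2R)-oxiran-2-yl]acetate | CCOC(=O)C[C@@H]1CO1 | intermediate
3 | ethyl (3S)-3-hydroxy-5-methylhex-5-enoate | CCOC(=O)C[C@@H](O)CC(C)=C | intermediate
4 | pent-1-en-4-yne | C=CCC#C | starting material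
5 | dimethyl[(1E)-2-methylpenta-1,4-dien-1-yl]alumane | C[Al](C)/C=C(\C)CC=C | intermediate (not isolated)
6 | (2E)-3-methylhexa-2,5-dien-1-ol | OC/C=C(\C)CC=C | intermediate
7 | (2E)-3-methylhexa-2,5-dien-1-yl (3S)-3-hydroxy-5-methylhex-5-enoate | O=C(OC/C=C(\C)CC=C)C[C@@H](O)CC(C)=C | intermediate
8 | (2S,3S)-3-hydroxy-5-methyl-2-[(3S)-3-methylhexa-1,5-dien-3-yl]hex-5-enoic acid (in the flask first as its dilithium salt) | OC(=O)[C@@H]([C@](C)(C=C)CC=C)[C@@H](O)CC(C)=C | intermediate (not isolated)
9 | (1S,2S,7S)-2-ethenyl-7-hydroxy-2,5-dimethylcyclohept-4-ene-1-carboxylic acid | OC(=O)[C@H]1[C@](C)(C=C)CC=C(C)C[C@@H]1O | intermediate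
10 | 1-[(1S,2S,7S)-2-ethenyl-7-hydroxy-2,5-dimethylcyclohept-4-en-1-yl]-2-methylpropan-1-one | CC(C)C(=O)[C@H]1[C@](C)(C=C)CC=C(C)C[C@@H]1O | intermediate
11 | 1-[(1S,2R,7S)-2-acetyl-7-hydroxy-2,5-dimethylcyclohept-4-en-1-yl]-2-methylpropan-1-one | CC(C)C(=O)[C@H]1[C@](C)(C(C)=O)CC=C(C)C[C@@H]1O | intermediate
12 | (3R,3aS,4S,8aR)-3,4-dihydroxy-6,8a-dimethyl-3-(propan-2-yl)-3,3a,4,5,8,8a-hexahydroazulen-1(2H)-one | O=C1C[C@@](O)(C(C)C)[C@@H]2[C@@H](O)CC(C)=CC[C@]21C | intermediate
13 | (3R,3aS,4S,8aR)-3-hydroxy-6,8a-dimethyl-1-oxo-3-(propan-2-yl)-1,2,3,3a,4,5,8,8a-octahydroazulen-4-yl 4-methoxybenzoate | O=C1C[C@@](O)(C(C)C)[C@@H]2[C@@H](OC(=O)c3ccc(OC)cc3)CC(C)=CC[C@]21C | intermediate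
14 | (1R,3R,3aS,4S,8aR)-1,3-dihydroxy-6,8a-dimethyl-3-(propan-2-yl)-1,2,3,3a,4,5,8,8a-octahydroazulen-4-yl 4-methoxybenzoate | O[C@@H]1C[C@@](O)(C(C)C)[C@@H]2[C@@H](OC(=O)c3ccc(OC)cc3)CC(C)=CC[C@]21C | intermediate
15 | (1R,3R,3aS,4S,8aR)-3-hydroxy-4-[(4-methoxybenzoyl)oxy]-6,8a-dimethyl-3-(propan-2-yl)-1,2,3,3a,4,5,8,8a-octahydroazulen-1-yl (2Z)-2-methylbut-2-enoate | C/C=C(/C)C(=O)O[C@@H]1C[C@@](O)(C(C)C)[C@@H]2[C@@H](OC(=O)c3ccc(OC)cc3)CC(C)=CC[C@]21C | target

Total step count: 11
Longest linear sequence: 10 steps (steps 1, 2, 4, 5, 6, 7, 8, 9, 10, 11)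

Steps most likely to fail

Step 5. What may go wrong: expulsion of the allylic alkoxide from the dianion before the sigmatropic shift, erosion of facial control while the quaternary centre forms, or deactivation of the ruthenium carbene by the unpurified amine- and lithium-containing mixture. The fallback sets out from 7 and returns at 9. The hydroxyl of 7 would be silylated (TBSCl, imidazole, DMF) to (2E)-3-methylhexa-2,5-dien-1-yl (3S)-3-[(tert-butyldimethylsilyl)oxy]-5-methylhex-5-enoate F1. F1 would be converted into its O-trimethylsilyl ketene acetal (LDA, TMSCl, THF–DMPU, −78 °C, the solvent pair that places C6 cis to the silyloxy group) and rearranged at 60 °C in a classical, non-chelated Ireland–Claisen reaction. Hydrolysis would give the isolated acid (2S,3S)-3-[(tert-butyldimethylsilyl)oxy]-5-methyl-2-[(3S)-3-methylhexa-1,5-dien-3-yl]hex-5-enoic acid F2, at which stage any diastereomers would be removed. Ring-closing metathesis of purified F2 as a separate step would give (1S,2S,7S)-7-[(tert-butyldimethylsilyl)oxy]-2-ethenyl-2,5-dimethylcyclohept-4-ene-1-carboxylic acid F3, and Bu4NF would release 9.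

Step 6. What may go wrong: slow addition of the secondary alkyllithium to the hindered dilithium salt, with enolisation or retro-aldol opening of the ring on warming. The fallback sets out from 9 and returns at 10. Acid 9 would be coupled with N,O-dimethylhydroxylamine hydrochloride (EDC·HCl, HOBt, iPr2NEt) to the amide (1S,2S,7S)-2-ethenyl-7-hydroxy-N-methoxy-N,2,5-trimethylcyclohept-4-ene-1-carboxamide F4. F4 would then be treated with isopropylmagnesium chloride (iPrMgCl, excess, THF, 0 °C); the magnesium chelate of the tetrahedral intermediate should give 10 on work-up.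

Step 8. What may go wrong: slow enolendo ring closure, so that proton transfer to C5 (epimerisation), retro-aldol cleavage of the C5–C6 bond or dehydration of the aldol competes. The fallback sets out from 11 and returns at 12. The methyl ketone would be trapped as its kinetic silyl enol ether (LiN(SiMe3)2, TMSCl, −78 °C; the hydroxyl is silylated as well) to give 1-[(1S,2R,7S)-2,5-dimethyl-7-[(trimethylsilyl)oxy]-2-{1-[(trimethylsilyl)oxy]ethenyl}cyclohept-4-en-1-yl]-2-methylpropan-1-one F5. NBS would convert F5 into 1-[(1S,2R,7S)-2-(bromoacetyl)-7-hydroxy-2,5-dimethylcyclohept-4-en-1-yl]-2-methylpropan-1-one F6, the silyl ether being lost on work-up. SmI2 (2.2 equiv, THF, −78 °C) would then generate the trivalent samarium enolate regiospecifically under neutral conditions and close the ring by an intramolecular Reformatsky reaction through a chelate, giving 12.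

Further compounds
F1 | step 5 | (2E)-3-methylhexa-2,5-dien-1-yl (3S)-3-[(tert-butyldimethylsilyl)oxy]-5-methylhex-5-enoate | O=C(OC/C=C(\C)CC=C)C[C@@H](O[Si](C)(C)C(C)(C)C)CC(C)=C
F2 | step 5 | (2S,3S)-3-[(tert-butyldimethylsilyl)oxy]-5-methyl-2-[(3S)-3-methylhexa-1,5-dien-3-yl]hex-5-enoic acid | OC(=O)[C@@H]([C@](C)(C=C)CC=C)[C@@H](O[Si](C)(C)C(C)(C)C)CC(C)=C
F3 | step 5 | (1S,2S,7S)-7-[(tert-butyldimethylsilyl)oxy]-2-ethenyl-2,5-dimethylcyclohept-4-ene-1-carboxylic acid | OC(=O)[C@H]1[C@](C)(C=C)CC=C(C)C[C@@H]1O[Si](C)(C)C(C)(C)C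
F4 | step 6 | (1S,2S,7S)-2-ethenyl-7-hydroxy-N-methoxy-N,2,5-trimethylcyclohept-4-ene-1-carboxamide | CON(C)C(=O)[C@H]1[C@](C)(C=C)CC=C(C)C[C@@H]1O
F5 | step 8 | 1-[(1S,2R,7S)-2,5-dimethyl-7-[(trimethylsilyl)oxy]-2-{1-[(trimethylsilyl)oxy]ethenyl}cyclohept-4-en-1-yl]-2-methylpropan-1-one | CC(C)C(=O)[C@H]1[C@](C)(C(=C)O[Si](C)(C)C)CC=C(C)C[C@@H]1O[Si](C)(C)C
F6 | step 8 | 1-[(1S,2R,7S)-2-(bromoacetyl)-7-hydroxy-2,5-dimethylcyclohept-4-en-1-yl]-2-methylpropan-1-one | CC(C)C(=O)[C@H]1[C@](C)(C(=O)CBr)CC=C(C)C[C@@H]1O
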